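**Retrosynthetic overview**
1. Numbering: C1 = oxirane carbon bearing C7H2OBz, C2 = CHOH, C3 = CHOBz, C4=C5 = alkene, C6 = oxirane CH.
2. Endgame: the C3 benzoate comes from invertive (Mitsunobu) esterification of an all-cis epoxy diol. The oxirane comes from C2-OH-directed epoxidation of C1=C6 in a cis-dihydrodiol.
3. Key disconnection: C1-C2 and C3-C4 are made together by an inverse-electron-demand [4+2] addition. The partners are methyl 2-oxo-2H-pyran-3-carboxylate (C4, C5, C6, C1, with C7 as the ester) and a Z-enediol bis-silyl ether (C2, C3). Loss of the lactone bridge as CO2 follows.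
4. Enabling feature: the oxirane C1-O-C6 next to the C4=C5 alkene is a masked C1=C6-C5=C4 diene. Its two termini flank the vicinal O-bearing sp3 pair C2-C3, which is a masked enediol. C7 on terminus C1 can be an ester, which makes that diene an electron-poor, chelating 2-pyrone.
5. Ring order: temporary 2-oxabicyclo[2.2.2]octenone, then cyclohexa-1,3-diene carbocycle, then oxirane.

Key step: step 2

Assumption: the sense of induction of the Cu(OTf)2/tBu-BOX catalyst is taken from the square-planar chelate (quadrant) model, which calls for the (R,R) ligand; both ligand antipodes are commercial, so the series can be corrected without changing the route.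

**Step 1**
Reactants: 1 (tert-butyldimethylsilyloxy)acetaldehyde
Product: 2 (Z)-1,2-bis(tert-butyldimethylsilyloxy)ethene
Conditions: TBSOTf, Et3N, CH2Cl2, 0 °C to rt
Reagents that add atoms: tert-butyldimethylsilyl triflate, CC(C)(C)[Si](C)(C)OS(=O)(=O)C(F)(F)F
Why: Soft enolisation and O-silylation (silyl enol ether formation) of an alpha-silyloxy aldehyde should give mainly the Z alkene, because 1,2-dioxygenated alkenes and the enolisation leading to them favour cis C-O bonds; no stereocentre is formed, and the minor E isomer is removed on Et3N-deactivated silica.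

**Step 2**
Reactants: 2 (Z)-1,2-bis(tert-butyldimethylsilyloxy)ethene; 3 methyl 2-oxo-2H-pyran-3-carboxylate
Product: 5 methyl (5R,6S)-5,6-bis(tert-butyldimethylsilyloxy)cyclohexa-1,3-diene-1-carboxylate, via bicyclic lactone 4 (not isolated)
Conditions: Cu(OTf)2 (10 mol %), (R,R)-tBu-BOX (11 mol %), 4 Å MS, CH2Cl2, -30 °C; then 1,10-phenanthroline (0.25 equiv), solvent switch to PhMe, 95 °C
Reagents that add atoms: none
Why: Bidentate binding of the lactone and ester carbonyls of 3 to the divalent copper centre lowers the pyrone LUMO, so the electron-rich alkene of 2 adds across pyrone C6 and C3 (target C4 and C1) in a concerted, asynchronous inverse-electron-demand Diels-Alder reaction in which C3-C4 leads and C1-C2 follows, and heating then expels the O-C(=O) bridge of 4 as CO2 by retro-[4+2]. The closest known reaction type is the chiral Lewis acid catalysed cycloaddition of 3-carboalkoxy-2-pyrones with enol ethers, silyl enol ethers and 1,3-dioxoles, followed by thermal CO2 extrusion to arene cis-dihydrodiol derivatives. The carbocycle C1-C6 is closed intermolecularly by suprafacial [4π+2π] addition through a boat-like bicyclo[2.2.2] transition state, and the temporary lactone ring is removed again by the cycloreversion. C2 and C3 are set cis by the Z geometry of 2, and their absolute configuration by the ligand, whose tert-butyl group beside the pyrone ring leaves only the Re face of pyrone C6 open, together with the endo orientation of both silyloxy groups; the stereocentres at C1 and C4 of 4 are transient and vanish with CO2. No regiochemical issue exists because 2 is C2v-symmetric, but endo selectivity is required, since an exo adduct on the same face would give the enantiomeric diene, and it is secured by the clash of exo silyloxy groups with the catalyst-bound lactone bridge. 1,10-Phenanthroline masks the copper salt before heating so that 5 should not lose silanol and aromatise.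

**Step 3**
Reactants: 5 methyl (5R,6S)-5,6-bis(tert-butyldimethylsilyloxy)cyclohexa-1,3-diene-1-carboxylate
Product: 6 [(5R,6S)-5,6-bis(tert-butyldimethylsilyloxy)cyclohexa-1,3-dien-1-yl]methanol
Conditions: iBu2AlH (2.5 equiv), CH2Cl2, -78 °C; aq. potassium sodium tartrate
Reagents that add atoms: none
Why: 1,2-Reduction of a conjugated ester with iBu2AlH at low temperature should stop at the allylic alcohol, bring C7 to the oxidation level of the target, and leave the silyl ethers, the diene, C2 and C3 untouched.

**Step 4**
Reactants: 6 [(5R,6S)-5,6-bis(tert-butyldimethylsilyloxy)cyclohexa-1,3-dien-1-yl]methanol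
Product: 7 [(5R,6S)-5,6-bis(tert-butyldimethylsilyloxy)cyclohexa-1,3-dien-1-yl]methyl benzoate
Conditions: BzCl, pyridine, DMAP (cat.), CH2Cl2, 0 °C
Reagents that add atoms: benzoyl chloride, O=C(Cl)c1ccccc1
Why: DMAP-catalysed acylation of the only free, primary hydroxyl installs the C7 benzoate under basic conditions that the acid-sensitive diene tolerates; no stereocentre is touched.

**Step 5**
Reactants: 7 [(5R,6S)-5,6-bis(tert-butyldimethylsilyloxy)cyclohexa-1,3-dien-1-yl]methyl benzoate
Product: 8 [(5R,6S)-5,6-dihydroxycyclohexa-1,3-dien-1-yl]methyl benzoate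
Conditions: Bu4NF, AcOH (1:1, 2.5 equiv each), THF, 0 °C to rt
Reagents that add atoms: none
Why: Fluoride-mediated silyl ether cleavage buffered with AcOH should free both secondary hydroxyls without strong acid (no dehydrative aromatisation) and without free alkoxide (no benzoyl migration), leaving C2 and C3 unchanged.

**Step 6**
Reactants: 8 [(5R,6S)-5,6-dihydroxycyclohexa-1,3-dien-1-yl]methyl benzoate
Product: 9 [(1R,2R,3R,6S)-2,3-dihydroxy-7-oxabicyclo[4.1.0]hept-4-en-1-yl]methyl benzoate
Conditions: VO(acac)2 (5 mol %), tBuOOH (1.1 equiv, decane), CH2Cl2, 0 °C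
Reagents that add atoms: tert-butyl hydroperoxide, CC(C)(C)OO
Why: In this vanadium-catalysed hydroxyl-directed epoxidation the C2 hydroxyl, held pseudoaxial by A(1,2) strain with the C1 side chain, binds the metal peroxide and delivers oxygen to the more electron-rich trisubstituted C1=C6 alkene on its own face, which sets C1 and C6 syn to C2-OH, whereas the pseudoequatorial C3 hydroxyl directs the C4=C5 alkene only poorly.

**Step 7**
Reactants: 9 [(1R,2R,3R,6S)-2,3-dihydroxy-7-oxabicyclo[4.1.0]hept-4-en-1-yl]methyl benzoate
Product: 10 (-)-pipoxide, [(1R,2R,3S,6S)-3-(benzoyloxy)-2-hydroxy-7-oxabicyclo[4.1.0]hept-4-en-1-yl]methyl benzoate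
Conditions: PPh3, DIAD, PhCO2H (1.3 equiv each), THF, 0 °C
Reagents that add atoms: benzoic acid, O=C(O)c1ccccc1
Why: In the Mitsunobu esterification the less hindered allylic C3 hydroxyl forms the oxyphosphonium ion and is displaced by benzoate in an SN2 process from the open face opposite the oxirane and C2-OH, which inverts C3 to the trans arrangement and installs the second benzoate, while the C2 hydroxyl next to the fully substituted C1 stays free and, being cis, cannot displace the leaving group.

**Compound list**
1 | (tert-butyldimethylsilyloxy)acetaldehyde | CC(C)(C)[Si](C)(C)OCC=O | starting material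
2 | (Z)-1,2-bis(tert-butyldimethylsilyloxy)ethene | CC(C)(C)[Si](C)(C)O/C=C\O[Si](C)(C)C(C)(C)C | intermediate
3 | methyl 2-oxo-2H-pyran-3-carboxylate | COC(=O)C1=CC=COC1=O | starting material
4 | methyl (1S,4R,7R,8S)-7,8-bis(tert-butyldimethylsilyloxy)-3-oxo-2-oxabicyclo[2.2.2]oct-5-ene-4-carboxylate (endo adduct, both silyloxy groups anti to the lactone bridge) | COC(=O)[C@]12C=C[C@H](OC1=O)[C@@H](O[Si](C)(C)C(C)(C)C)[C@H]2O[Si](C)(C)C(C)(C)C | intermediate
5 | methyl (5R,6S)-5,6-bis(tert-butyldimethylsilyloxy)cyclohexa-1,3-diene-1-carboxylate (cis) | COC(=O)C1=CC=C[C@@H](O[Si](C)(C)C(C)(C)C)[C@H]1O[Si](C)(C)C(C)(C)C | intermediate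
6 | [(5R,6S)-5,6-bis(tert-butyldimethylsilyloxy)cyclohexa-1,3-dien-1-yl]methanol | OCC1=CC=C[C@@H](O[Si](C)(C)C(C)(C)C)[C@H]1O[Si](C)(C)C(C)(C)C | intermediate
7 | [(5R,6S)-5,6-bis(tert-butyldimethylsilyloxy)cyclohexa-1,3-dien-1-yl]methyl benzoate | O=C(OCC1=CC=C[C@@H](O[Si](C)(C)C(C)(C)C)[C@H]1O[Si](C)(C)C(C)(C)C)c1ccccc1 | intermediate
8 | [(5R,6S)-5,6-dihydroxycyclohexa-1,3-dien-1-yl]methyl benzoate (cis-diol) | O=C(OCC1=CC=C[C@@H](O)[C@H]1O)c1ccccc1 | intermediate
9 | [(1R,2R,3R,6S)-2,3-dihydroxy-7-oxabicyclo[4.1.0]hept-4-en-1-yl]methyl benzoate (oxirane O, C2-OH and C3-OH all cis) | O=C(OC[C@]12O[C@H]1C=C[C@@H](O)[C@H]2O)c1ccccc1 | intermediate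
10 | (-)-pipoxide, [(1R,2R,3S,6S)-3-(benzoyloxy)-2-hydroxy-7-oxabicyclo[4.1.0]hept-4-en-1-yl]methyl benzoate | O=C(OC[C@]12O[C@H]1C=C[C@H](OC(=O)c1ccccc1)[C@H]2O)c1ccccc1 | target

Total step count: 7. Longest linear sequence: 7 steps (1 to 10).

**Steps most likely to fail**

**Step 2.**
- What may go wrong: slow cycloaddition of the hindered acyclic bis-silyl ether; leakage through the exo mode or through open-chain Mukaiyama-Michael silyl transfer, which lowers the enantiomeric purity of the diene; loss of silanol with aromatisation during the hot CO2 extrusion.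
- Fallback, setting out from 2 and coming back at 6: catalyst control is replaced by auxiliary control, with isolation of the bicycle. Commercial 2-oxo-2H-pyran-3-carboxylic acid is esterified (DCC, DMAP) with (R)-pantolactone to the pyrone ester F1. Eu(fod)3-promoted cycloaddition with 2 gives the bicyclic lactone F2. Its diastereomers are separated by crystallisation or chromatography, so that wrong-face and exo adducts are not carried on. CO2 is then removed at room temperature with Pd(PPh3)4: zerovalent palladium ionises the allylic lactone C-O bond, and decarboxylative 1,4-elimination gives the dienoate F3. Excess iBu2AlH cleaves the auxiliary and gives 6.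

**Step 6.**
- What may go wrong: poor site selectivity between the two allylic-alcohol alkenes; oxidation of the pseudoequatorial C3 hydroxyl followed by aromatisation.
- Fallback, setting out from 6 and coming back at 10: the directing element is changed. Buffered Bu4NF removes both silyl groups from 6 to give the triol F4, in which the primary C7 hydroxyl and the C2 hydroxyl both flank only the C1=C6 alkene. VO(acac)2/tBuOOH epoxidation, anchored at these two hydroxyls, should give the epoxy triol F5. A double Mitsunobu reaction with two equivalents of benzoic acid esterifies C7-OH and inverts C3 in the same operation, giving 10.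

**Step 7.**
- What may go wrong: SN2′ attack at C5; elimination of the activated C3 oxygen with aromatisation; acid-promoted opening of the vinyl oxirane.
- Fallback, setting out from 9 and coming back at 10: displacement is replaced by an oxidation and directed reduction sequence. MnO2 oxidises only the allylic C3 hydroxyl to the enone F6. Me4NBH(OAc)3, bound to the C2 hydroxyl, delivers hydride to C3 from the face of that hydroxyl and should give the trans-diol F7. One equivalent of BzCl in pyridine at -30 °C acylates the less hindered allylic C3 hydroxyl to give 10.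

**Further compounds**
F1 | step 2 | (3R)-4,4-dimethyl-2-oxooxolan-3-yl 2-oxo-2H-pyran-3-carboxylate | O=C(O[C@H]1C(=O)OCC1(C)C)C1=CC=COC1=O
F2 | step 2 | (R)-pantolactone ester analogue of lactone 4, same configuration of the bicycle | O=C(O[C@H]3C(=O)OCC3(C)C)[C@]12C=C[C@H](OC1=O)[C@@H](O[Si](C)(C)C(C)(C)C)[C@H]2O[Si](C)(C)C(C)(C)C
F3 | step 2 | (R)-pantolactone ester analogue of dienoate 5, same configuration at C2 and C3 | O=C(O[C@H]1C(=O)OCC1(C)C)C1=CC=C[C@@H](O[Si](C)(C)C(C)(C)C)[C@H]1O[Si](C)(C)C(C)(C)C
F4 | step 6 | (1R,2S)-3-(hydroxymethyl)cyclohexa-3,5-diene-1,2-diol | OCC1=CC=C[C@@H](O)[C@H]1O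
F5 | step 6 | (1R,2R,3R,6S)-1-(hydroxymethyl)-7-oxabicyclo[4.1.0]hept-4-ene-2,3-diol | OC[C@]12O[C@H]1C=C[C@@H](O)[C@H]2O
F6 | step 7 | [(1R,2S,6S)-2-hydroxy-3-oxo-7-oxabicyclo[4.1.0]hept-4-en-1-yl]methyl benzoate | O=C(OC[C@]12O[C@H]1C=CC(=O)[C@H]2O)c1ccccc1
F7 | step 7 | [(1R,2R,3S,6S)-2,3-dihydroxy-7-oxabicyclo[4.1.0]hept-4-en-1-yl]methyl benzoate (trans-diol) | O=C(OC[C@]12O[C@H]1C=C[C@H](O)[C@H]2O)c1ccccc1
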